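The route is built on disconnecting the C22–C23 bond of ring D. The only carbon between O21 and C23 is the methylene C22, and C23 is the β-carbon of a C9=C23–C17=O enone in ring C, so a C22 radical carried on the C20 oxygen can add 5-exo to C23. This single operation closes ring D across ring C, fixes C23 cis to O21 and leaves the C17 ketone for the later attachment of ring A at C9. The precursor is an (S)-4,4-dimethylcyclohex-2-enone with a (phenylselanyl)methoxy group at C20 and a tert-butyldiphenylsilyloxymethyl group at C9.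

Key step: step 7

Remarks on the chemistry
- Atom labels follow the atom order of the target SMILES. Ring A = C5, C6, C7, C8, C14, C16; ring B (lactone) = C8, C9, C10, O11, C12, C14; ring C = C9, C17, C19, C20, C24, C23; ring D = C20, O21, C22, C23, C24.
- Precursor design: the C10 oxygen carries a tert-butyldiphenylsilyl group, which should survive the acidic chloromethylation and the tin hydride step and is later removed by buffered fluoride, not by base.
- Precursor design: C10 is installed before the C20 oxygen, so the two enone arms of the dienone differ and only the unsubstituted arm is borylated.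
- After the key step C10 is raised to the aldehyde level, so C9 is reactivated as a vinylogous acid and never as an enolate with a β-leaving group.
- Assumption: the sense of induction in steps 5 and 17 is assigned by analogy with cyclohex-2-enone, and the ligand antipode is chosen to give the configuration drawn.
- Assumption: compounds 4, 9, 10, 16, 23 and 27 are bought.

Step 1
Reactants: 1 4,4-dimethylcyclohex-2-en-1-one
Product: 2 4,4-dimethylcyclohexa-2,5-dien-1-one
Conditions: DDQ, dioxane, reflux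
Reagents that add atoms: none
Why: Quinone dehydrogenation of the enone (hydride abstraction from the dienol) should give the cross-conjugated dienone, which cannot aromatise because C24 is quaternary.

Step 2
Reactants: 2 4,4-dimethylcyclohexa-2,5-dien-1-one
Product: 3 2-iodo-4,4-dimethylcyclohexa-2,5-dien-1-one
Conditions: I2 (1.1 equiv), pyridine, CH2Cl2, 0 °C to rt
Reagents that add atoms: iodine, [I][I]
Why: α-Iodination of an enone by the pyridine addition, iodination and elimination sequence should place one iodine at C9, the stoichiometry limiting the reaction to one of the two equivalent arms.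

Step 3
Reactants: 3 2-iodo-4,4-dimethylcyclohexa-2,5-dien-1-one; 4 (tributylstannyl)methanol
Product: 5 2-(hydroxymethyl)-4,4-dimethylcyclohexa-2,5-dien-1-one
Conditions: Pd(PPh3)4 (5 mol %), dioxane, 90 °C
Reagents that add atoms: none
Why: Stille coupling of the α-iodoenone should install C10 with O11, the oxygen-bearing sp3 group transferring from tin in preference to butyl.

Step 4
Reactants: 5 2-(hydroxymethyl)-4,4-dimethylcyclohexa-2,5-dien-1-one
Product: 6 2-({[tert-butyl(diphenyl)silyl]oxy}methyl)-4,4-dimethylcyclohexa-2,5-dien-1-one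
Conditions: TBDPSCl, imidazole, CH2Cl2, rt
Reagents that add atoms: tert-butyl(chloro)diphenylsilane, CC(C)(C)[Si](Cl)(c1ccccc1)c1ccccc1
Why: Standard silylation of the primary allylic alcohol gives an ether that tolerates the acid of step 6 and the radical conditions of step 7.

Step 5
Reactants: 6 2-({[tert-butyl(diphenyl)silyl]oxy}methyl)-4,4-dimethylcyclohexa-2,5-dien-1-one
Product: 8 (S)-2-({[tert-butyl(diphenyl)silyl]oxy}methyl)-5-hydroxy-4,4-dimethylcyclohex-2-en-1-one, via boryl ketone 7 (not isolated)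
Conditions: B2pin2, CuCl (3 mol %), NaOtBu (6 mol %), 2,3-bis(tert-butylmethylphosphino)quinoxaline (QuinoxP*, one antipode, 3 mol %), MeOH (2 equiv), THF, rt; then NaBO3·4H2O, THF/H2O, 0 °C
Reagents that add atoms: bis(pinacolato)diboron, CC1(C)OB(OC1(C)C)B1OC(C)(C)C(C)(C)O1 (boron of 7); sodium perborate, [Na+].[O-]OB=O (oxygen O21)
Why: Copper-catalysed enantioselective conjugate borylation should take place at C20 of the unsubstituted enone arm (the α-substituted arm is slower), the chiral diphosphine choosing the enone face and so setting C20 as S, and oxidation of the C–B bond proceeds with retention.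

Step 6
Reactants: 8 (S)-2-({[tert-butyl(diphenyl)silyl]oxy}methyl)-5-hydroxy-4,4-dimethylcyclohex-2-en-1-one; 9 formaldehyde (as paraformaldehyde); 10 benzeneselenol
Product: 12 (S)-2-({[tert-butyl(diphenyl)silyl]oxy}methyl)-4,4-dimethyl-5-[(phenylselanyl)methoxy]cyclohex-2-en-1-one, via chloromethyl ether 11 (not isolated)
Conditions: (CH2O)n, TMSCl, CH2Cl2, 0 °C to rt, then evaporate; PhSeH, iPr2NEt, CH2Cl2, 0 °C
Reagents that add atoms: chlorotrimethylsilane, C[Si](C)(C)Cl (chlorine of 11 only)
Why: Condensation of the C20 alcohol with formaldehyde and chloride gives the chloromethyl ether, and the soft selenol displaces chloride (SN2) to give the O,Se-acetal without strong base, so the β-alkoxy enone should not eliminate.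

Step 7
Reactants: 12 (S)-2-({[tert-butyl(diphenyl)silyl]oxy}methyl)-4,4-dimethyl-5-[(phenylselanyl)methoxy]cyclohex-2-en-1-one
Product: 13 (1R,2S,5S)-2-({[tert-butyl(diphenyl)silyl]oxy}methyl)-8,8-dimethyl-6-oxabicyclo[3.2.1]octan-3-one
Conditions: Bu3SnH (1.3 equiv) and AIBN (0.2 equiv) added over 6 h by syringe pump, PhH (0.01 M), reflux
Reagents that add atoms: none
Why: The tributyltin radical abstracts the phenylselanyl group from C22, the nucleophilic α-alkoxymethyl radical adds to the electron-poor β-carbon C23 of the C9=C23–C17=O enone, and the resulting C9 α-keto radical is reduced by Bu3SnH. The closest known reaction type is the 5-exo cyclisation of α-alkoxymethyl radicals generated from O,Se-acetals onto alkenes and enones (Ueno–Stork-type radical cyclisation). Ring D (C20, O21, C22, C23, C24) closes in the 5-exo-trig mode and bridges ring C. C23 is controlled by the tether, because a radical held on the axial C20 oxygen can reach only the same face of C23, so the bridge must be cis; C9 should take hydrogen on the face away from the axial C24 methyl, and its configuration is erased in step 9 in any case. The step needs 5-exo attack at C23 over 6-endo attack at C9, secured by the polarity match and the shorter tether, and cyclisation over direct reduction of the C22 radical, secured by slow addition of Bu3SnH at high dilution; the C10–O bond should survive because β-scission of a carbon–oxygen bond from the C9 radical is slow.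

Step 8
Reactants: 13 (1R,2S,5S)-2-({[tert-butyl(diphenyl)silyl]oxy}methyl)-8,8-dimethyl-6-oxabicyclo[3.2.1]octan-3-one
Product: 14 (1R,2S,5S)-2-(hydroxymethyl)-8,8-dimethyl-6-oxabicyclo[3.2.1]octan-3-one
Conditions: HF·pyridine, pyridine, THF, 0 °C to rt
Reagents that add atoms: none
Why: Fluoride cleavage of the Si–O bond under buffered, non-basic conditions should free the C10 alcohol without E1cB loss of the β-oxygen or retro-aldol cleavage.

Step 9
Reactants: 14 (1R,2S,5S)-2-(hydroxymethyl)-8,8-dimethyl-6-oxabicyclo[3.2.1]octan-3-one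
Product: 15 (1S,5S,Z)-2-(hydroxymethylidene)-8,8-dimethyl-6-oxabicyclo[3.2.1]octan-3-one (enol form of the 2-formyl ketone)
Conditions: Dess–Martin periodinane, NaHCO3, CH2Cl2, 0 °C to rt
Reagents that add atoms: none
Why: Dess–Martin oxidation gives the β-keto aldehyde, which should enolise fully to the hydrogen-bonded hydroxymethylidene ketone, making C9 trigonal and activating it regiospecifically as a vinylogous acid.

Step 10
Reactants: 16 cyclohexane-1,2-dione
Product: 17 2-{[tert-butyl(dimethyl)silyl]oxy}cyclohex-2-en-1-one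
Conditions: TBSCl, Et3N, DMAP (cat.), CH2Cl2, 0 °C to rt
Reagents that add atoms: tert-butyl(chloro)dimethylsilane, CC(C)(C)[Si](C)(C)Cl
Why: The dione reacts through its enol tautomer, and O-silylation gives the silyl enol ether that later becomes the C14 oxygen function of ring A.

Step 11
Reactants: 17 2-{[tert-butyl(dimethyl)silyl]oxy}cyclohex-2-en-1-one
Product: 18 rac-2-{[tert-butyl(dimethyl)silyl]oxy}cyclohex-2-en-1-ol
Conditions: NaBH4, CeCl3·7H2O, MeOH, −78 °C
Reagents that add atoms: none
Why: Luche 1,2-reduction of the enone should give the allylic alcohol; it is used racemic because its carbinol centre is destroyed in step 13.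

Step 12
Reactants: 15 (1S,5S,Z)-2-(hydroxymethylidene)-8,8-dimethyl-6-oxabicyclo[3.2.1]octan-3-one; 18 rac-2-{[tert-butyl(dimethyl)silyl]oxy}cyclohex-2-en-1-ol
Product: 19 (1S,5S,E)-2-{[(2-{[tert-butyl(dimethyl)silyl]oxy}cyclohex-2-en-1-yl)oxy]methylidene}-8,8-dimethyl-6-oxabicyclo[3.2.1]octan-3-one (both configurations at the cyclohexenyl carbinol carbon)
Conditions: PPh3, DIAD, THF, 0 °C to rt
Reagents that add atoms: none
Why: Mitsunobu alkylation of the acidic hydroxymethylidene ketone by the allylic alcohol should give the allyl vinyl ether; attack at either allyl terminus gives the same ether because the 2-silyloxyallyl unit is symmetrical, and O-alkylation at the C17 oxygen or C-alkylation at C9 would converge on 20 in step 13.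

Step 13
Reactants: 19 (1S,5S,E)-2-{[(2-{[tert-butyl(dimethyl)silyl]oxy}cyclohex-2-en-1-yl)oxy]methylidene}-8,8-dimethyl-6-oxabicyclo[3.2.1]octan-3-one
Product: 20 (1S,2R,5S)-2-(2-{[tert-butyl(dimethyl)silyl]oxy}cyclohex-2-en-1-yl)-8,8-dimethyl-3-oxo-6-oxabicyclo[3.2.1]octane-2-carbaldehyde (both C8 epimers)
Conditions: PhMe, 150 °C, sealed tube
Reagents that add atoms: none
Why: Claisen rearrangement of the allyl ether of a hydroxymethylidene ketone forms the C8–C9 bond and the quaternary centre; C8 should bond to the C9 face syn to the O21–C22 bridge because the other face is blocked by the C24 methyl that is syn-axial to C9, which gives C9 as R with C10 axial, while C8 forms as both epimers and is corrected in step 17.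

Step 14
Reactants: 20 (1S,2R,5S)-2-(2-{[tert-butyl(dimethyl)silyl]oxy}cyclohex-2-en-1-yl)-8,8-dimethyl-3-oxo-6-oxabicyclo[3.2.1]octane-2-carbaldehyde
Product: 21 (1S,2R,5S)-2-(2-{[tert-butyl(dimethyl)silyl]oxy}cyclohex-2-en-1-yl)-2-(hydroxymethyl)-8,8-dimethyl-6-oxabicyclo[3.2.1]octan-3-one (both C8 epimers)
Conditions: NaBH4, THF/EtOH, −40 °C
Reagents that add atoms: none
Why: Borohydride should reduce the C10 aldehyde at low temperature while the C17 ketone (flanked by quaternary C9) and the silyl enol ether are left, returning the C10 alcohol whose oxygen becomes O11.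

Step 15
Reactants: 21 (1S,2R,5S)-2-(2-{[tert-butyl(dimethyl)silyl]oxy}cyclohex-2-en-1-yl)-2-(hydroxymethyl)-8,8-dimethyl-6-oxabicyclo[3.2.1]octan-3-one
Product: 22 (1S,2R,5S)-2-(hydroxymethyl)-8,8-dimethyl-2-(2-oxocyclohex-3-en-1-yl)-6-oxabicyclo[3.2.1]octan-3-one (both C8 epimers)
Conditions: Pd(OAc)2 (1.1 equiv), MeCN, 40 °C
Reagents that add atoms: none
Why: Saegusa–Ito oxidation (palladation of the silyl enol ether at C16, β-hydride elimination toward C5) should give the ring A enone C14(=O)–C16=C5 regiospecifically.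

Step 16
Reactants: 23 3,3-diethoxyprop-1-yne
Product: 24 2-(3,3-diethoxyprop-1-en-2-yl)-4,4,5,5-tetramethyl-1,3,2-dioxaborolane
Conditions: B2pin2, CuCl (5 mol %), 1,3-dimesitylimidazolinium chloride (5 mol %), NaOtBu (20 mol %), MeOH (2 equiv), THF, −50 °C to rt
Reagents that add atoms: bis(pinacolato)diboron, CC1(C)OB(OC1(C)C)B1OC(C)(C)C(C)(C)O1
Why: Copper-catalysed protoboration of a terminal alkyne, which with an N-heterocyclic carbene ligand and propargylic oxygen substituents should deliver boron to the internal carbon, gives the 1,1-disubstituted alkenylboronate that carries C1, C2 and C3 as a masked enal.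

Step 17
Reactants: 22 (1S,2R,5S)-2-(hydroxymethyl)-8,8-dimethyl-2-(2-oxocyclohex-3-en-1-yl)-6-oxabicyclo[3.2.1]octan-3-one; 24 2-(3,3-diethoxyprop-1-en-2-yl)-4,4,5,5-tetramethyl-1,3,2-dioxaborolane
Product: 26 (1S,2R,5S)-2-[(1S,4R)-4-(3,3-diethoxyprop-1-en-2-yl)-2-oxocyclohexyl]-2-(hydroxymethyl)-8,8-dimethyl-6-oxabicyclo[3.2.1]octan-3-one, via C8-epimeric adducts 25 (not isolated)
Conditions: [Rh(cod)Cl]2 (2.5 mol %), (R)-BINAP (6 mol %), K3PO4 (0.5 equiv), dioxane/H2O 10:1, 50 °C; then K2CO3, MeOH, rt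
Reagents that add atoms: none
Why: Hayashi–Miyaura conjugate addition under catalyst control should set C5 as R (same CIP ordering as the (R)-3-alkenylcyclohexanones obtained with (R)-BINAP), and base then equilibrates C8 through the C14 enolate to the trans-2,5-diequatorial ketone (C8 S), which removes the C8 mixture from step 13.

Step 18
Reactants: 26 (1S,2R,5S)-2-[(1S,4R)-4-(3,3-diethoxyprop-1-en-2-yl)-2-oxocyclohexyl]-2-(hydroxymethyl)-8,8-dimethyl-6-oxabicyclo[3.2.1]octan-3-one; 27 1,3-dithiane
Product: 29 (1S,2R,5S)-2-[(1S,2S,4R)-4-(3,3-diethoxyprop-1-en-2-yl)-2-(1,3-dithian-2-yl)-2-hydroxycyclohexyl]-2-(hydroxymethyl)-8,8-dimethyl-6-oxabicyclo[3.2.1]octan-3-one, via 2-lithio-1,3-dithiane 28 (not isolated)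
Conditions: 27, n-BuLi, THF, −30 °C; add 26 (0.33 equiv), −78 to −30 °C; aq NH4Cl
Reagents that add atoms: none
Why: Corey–Seebach addition: the bulky sulfur-stabilised anion should attack the ring A ketone C14 (the C17 ketone next to quaternary C9 is spared) from the equatorial direction, trans to the C9 substituent on C8, so the new C12–C14 bond is equatorial and the tertiary hydroxyl axial and cis to C9, which is the S configuration at C14 of the target.

Step 19
Reactants: 29 (1S,2R,5S)-2-[(1S,2S,4R)-4-(3,3-diethoxyprop-1-en-2-yl)-2-(1,3-dithian-2-yl)-2-hydroxycyclohexyl]-2-(hydroxymethyl)-8,8-dimethyl-6-oxabicyclo[3.2.1]octan-3-one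
Product: 31 C12 lactol of the target (ring B closed as the hemiacetal; both anomers), via open hydroxy dialdehyde 30 (not isolated)
Conditions: PhI(O2CCF3)2, MeCN/H2O 9:1, 0 °C to rt
Reagents that add atoms: water, O
Why: Hypervalent iodine oxidises the dithiane sulfur and water releases the C12 aldehyde, which the C10 hydroxyl traps as the six-membered lactol, while the trifluoroacetic acid set free hydrolyses the diethyl acetal to the enal.

Step 20
Reactants: 31 C12 lactol of the target
Product: 32 target CNP0525385.1 (C5 R, C8 S, C9 R, C14 S, C20 S, C23 S)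
Conditions: SO3·pyridine, DMSO, Et3N, CH2Cl2, 0 °C to rt
Reagents that add atoms: none
Why: Parikh–Doering oxidation converts the lactol carbon C12 into the lactone carbonyl; the tertiary C14 hydroxyl and the enal are inert, and an activated-DMSO oxidant is chosen because it should not cleave the C12–C14 bond of the α-hydroxy lactol.

Compound list
1 | 4,4-dimethylcyclohex-2-en-1-one | CC1(C)CCC(=O)C=C1 | starting material
2 | 4,4-dimethylcyclohexa-2,5-dien-1-one | CC1(C)C=CC(=O)C=C1 | intermediate
3 | 2-iodo-4,4-dimethylcyclohexa-2,5-dien-1-one | CC1(C)C=CC(=O)C(I)=C1 | intermediate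
4 | (tributylstannyl)methanol | CCCC[Sn](CCCC)(CCCC)CO | starting material
5 | 2-(hydroxymethyl)-4,4-dimethylcyclohexa-2,5-dien-1-one | CC1(C)C=CC(=O)C(CO)=C1 | intermediate
6 | 2-({[tert-butyl(diphenyl)silyl]oxy}methyl)-4,4-dimethylcyclohexa-2,5-dien-1-one | CC1(C)C=CC(=O)C(CO[Si](c2ccccc2)(c2ccccc2)C(C)(C)C)=C1 | intermediate
7 | (S)-2-({[tert-butyl(diphenyl)silyl]oxy}methyl)-4,4-dimethyl-5-(4,4,5,5-tetramethyl-1,3,2-dioxaborolan-2-yl)cyclohex-2-en-1-one | O=C1C[C@H](B2OC(C)(C)C(C)(C)O2)C(C)(C)C=C1CO[Si](c3ccccc3)(c3ccccc3)C(C)(C)C | intermediate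
8 | (S)-2-({[tert-butyl(diphenyl)silyl]oxy}methyl)-5-hydroxy-4,4-dimethylcyclohex-2-en-1-one | O=C1C[C@H](O)C(C)(C)C=C1CO[Si](c2ccccc2)(c2ccccc2)C(C)(C)C | intermediate
9 | formaldehyde (used as paraformaldehyde) | C=O | starting material
10 | benzeneselenol | [SeH]c1ccccc1 | starting material
11 | (S)-2-({[tert-butyl(diphenyl)silyl]oxy}methyl)-5-(chloromethoxy)-4,4-dimethylcyclohex-2-en-1-one | O=C1C[C@H](OCCl)C(C)(C)C=C1CO[Si](c2ccccc2)(c2ccccc2)C(C)(C)C | intermediate
12 | (S)-2-({[tert-butyl(diphenyl)silyl]oxy}methyl)-4,4-dimethyl-5-[(phenylselanyl)methoxy]cyclohex-2-en-1-one | O=C1C[C@H](OC[Se]c2ccccc2)C(C)(C)C=C1CO[Si](c3ccccc3)(c3ccccc3)C(C)(C)C | intermediate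
13 | (1R,2S,5S)-2-({[tert-butyl(diphenyl)silyl]oxy}methyl)-8,8-dimethyl-6-oxabicyclo[3.2.1]octan-3-one | O=C1C[C@@H]2OC[C@H]([C@H]1CO[Si](c3ccccc3)(c3ccccc3)C(C)(C)C)C2(C)C | intermediate
14 | (1R,2S,5S)-2-(hydroxymethyl)-8,8-dimethyl-6-oxabicyclo[3.2.1]octan-3-one | O=C1C[C@@H]2OC[C@H]([C@H]1CO)C2(C)C | intermediate
15 | (1S,5S,Z)-2-(hydroxymethylidene)-8,8-dimethyl-6-oxabicyclo[3.2.1]octan-3-one | O=C1C[C@@H]2OC[C@H](/C1=C/O)C2(C)C | intermediate
16 | cyclohexane-1,2-dione | O=C1CCCCC1=O | starting material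
17 | 2-{[tert-butyl(dimethyl)silyl]oxy}cyclohex-2-en-1-one | O=C1CCCC=C1O[Si](C)(C)C(C)(C)C | intermediate
18 | rac-2-{[tert-butyl(dimethyl)silyl]oxy}cyclohex-2-en-1-ol | OC1CCCC=C1O[Si](C)(C)C(C)(C)C | intermediate
19 | (1S,5S,E)-2-{[(2-{[tert-butyl(dimethyl)silyl]oxy}cyclohex-2-en-1-yl)oxy]methylidene}-8,8-dimethyl-6-oxabicyclo[3.2.1]octan-3-one, carbinol carbon unspecified | O=C1C[C@@H]2OC[C@H](/C1=C\OC3CCCC=C3O[Si](C)(C)C(C)(C)C)C2(C)C | intermediate
20 | (1S,2R,5S)-2-(2-{[tert-butyl(dimethyl)silyl]oxy}cyclohex-2-en-1-yl)-8,8-dimethyl-3-oxo-6-oxabicyclo[3.2.1]octane-2-carbaldehyde, C8 unspecified | O=C[C@@]1(C2CCCC=C2O[Si](C)(C)C(C)(C)C)C(=O)C[C@@H]3OC[C@H]1C3(C)C | intermediate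
21 | (1S,2R,5S)-2-(2-{[tert-butyl(dimethyl)silyl]oxy}cyclohex-2-en-1-yl)-2-(hydroxymethyl)-8,8-dimethyl-6-oxabicyclo[3.2.1]octan-3-one, C8 unspecified | OC[C@@]1(C2CCCC=C2O[Si](C)(C)C(C)(C)C)C(=O)C[C@@H]3OC[C@H]1C3(C)C | intermediate
22 | (1S,2R,5S)-2-(hydroxymethyl)-8,8-dimethyl-2-(2-oxocyclohex-3-en-1-yl)-6-oxabicyclo[3.2.1]octan-3-one, C8 unspecified | OC[C@@]1(C2CCC=CC2=O)C(=O)C[C@@H]3OC[C@H]1C3(C)C | intermediate
23 | 3,3-diethoxyprop-1-yne | C#CC(OCC)OCC | starting material
24 | 2-(3,3-diethoxyprop-1-en-2-yl)-4,4,5,5-tetramethyl-1,3,2-dioxaborolane | C=C(B1OC(C)(C)C(C)(C)O1)C(OCC)OCC | intermediate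
25 | (1S,2R,5S)-2-[(4R)-4-(3,3-diethoxyprop-1-en-2-yl)-2-oxocyclohexyl]-2-(hydroxymethyl)-8,8-dimethyl-6-oxabicyclo[3.2.1]octan-3-one, C8 unspecified | C=C(C(OCC)OCC)[C@@H]1CCC(C(=O)C1)[C@]2(CO)C(=O)C[C@@H]3OC[C@H]2C3(C)C | intermediate
26 | (1S,2R,5S)-2-[(1S,4R)-4-(3,3-diethoxyprop-1-en-2-yl)-2-oxocyclohexyl]-2-(hydroxymethyl)-8,8-dimethyl-6-oxabicyclo[3.2.1]octan-3-one | C=C(C(OCC)OCC)[C@@H]1CC[C@H](C(=O)C1)[C@]2(CO)C(=O)C[C@@H]3OC[C@H]2C3(C)C | intermediate
27 | 1,3-dithiane | C1CSCSC1 | starting material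
28 | 2-lithio-1,3-dithiane | [Li]C1SCCCS1 | intermediate
29 | (1S,2R,5S)-2-[(1S,2S,4R)-4-(3,3-diethoxyprop-1-en-2-yl)-2-(1,3-dithian-2-yl)-2-hydroxycyclohexyl]-2-(hydroxymethyl)-8,8-dimethyl-6-oxabicyclo[3.2.1]octan-3-one | C=C(C(OCC)OCC)[C@@H]1CC[C@H]([C@](O)(C2SCCCS2)C1)[C@]3(CO)C(=O)C[C@@H]4OC[C@H]3C4(C)C | intermediate
30 | (1S,2R,5S)-2-[(1S,2S,4R)-2-formyl-2-hydroxy-4-(3-oxoprop-1-en-2-yl)cyclohexyl]-2-(hydroxymethyl)-8,8-dimethyl-6-oxabicyclo[3.2.1]octan-3-one | C=C(C=O)[C@@H]1CC[C@H]([C@](O)(C=O)C1)[C@]2(CO)C(=O)C[C@@H]3OC[C@H]2C3(C)C | intermediate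
31 | C12 lactol of the target (ring B hemiacetal, C12 unspecified) | C=C(C=O)[C@@H]1CC[C@H]2[C@]3(COC(O)[C@]2(O)C1)C(=O)C[C@@H]1OC[C@H]3C1(C)C | intermediate
32 | CNP0525385.1 (C5 R, C8 S, C9 R, C14 S, C20 S, C23 S) | C=C(C=O)[C@@H]1CC[C@H]2[C@]3(COC(=O)[C@]2(O)C1)C(=O)C[C@@H]1OC[C@H]3C1(C)C | target

Total step count: 20. Longest linear sequence: 17 steps (steps 1–9, 12–15 and 17–20, from compound 1).

Steps most likely to fail

1. Step 7. The C22 radical may be reduced before it cyclises, or the conformer with the C20 oxygen axial, which the bridging closure needs, may be too little populated. The fallback sets out from 2 and returns at 14; it closes ring D through the O21–C20 bond instead. The Grignard reagent [(dimethyl(propan-2-yloxy)silyl)methyl]magnesium chloride F1, made from the commercial chloromethylsilane and Mg, is added to dienone 2 under copper catalysis (CuBr·SMe2, chiral phosphoramidite). Trapping the magnesium enolate with monomeric formaldehyde should give the trans adduct (5R,6S)-5-{[dimethyl(propan-2-yloxy)silyl]methyl}-6-(hydroxymethyl)-4,4-dimethylcyclohex-2-en-1-one F2. Tamao–Fleming oxidation (KHF2, m-CPBA, DMF) should give the diol (5R,6S)-5,6-bis(hydroxymethyl)-4,4-dimethylcyclohex-2-en-1-one F3. With K2CO3 in MeOH its C22 hydroxyl should add to C20 of the remaining enone (intramolecular oxa-Michael addition, cis by necessity) to give 14.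

2. Step 17. Transmetalation of the α-branched alkenylboronate may be slow and lose out to protodeboronation, or the resident stereocentres may erode catalyst control. The fallback sets out from 22 and returns at 32; it uses a simple nucleophile and moves the oxidation of the side chain to the end. The same rhodium/(R)-BINAP conditions with potassium isopropenyltrifluoroborate (CH2=C(CH3)BF3K) should give the C8-epimeric isopropenyl adducts F4, equilibrated with K2CO3 in MeOH to the trans isopropenyl diketone F5. The conditions of steps 18 to 20 should then lead through the dithiane adduct F6, the open hydroxy aldehyde F7 (not isolated) and the isopropenyl lactol F8 to the isopropenyl lactone F9. Allylic oxidation of the isopropenyl methyl group (SeO2 cat., t-BuOOH, CH2Cl2) should give the allylic alcohol F10, which MnO2 should oxidise to 32.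

3. Step 18. Addition may stall through enolisation of the C14 ketone or its masking as the hemiketal of the C10 alkoxide, and the adduct may revert on warming. The fallback sets out from 26 and returns at 32; it delivers C12 at the acid oxidation level, so neither sulfur unmasking nor lactol oxidation is needed. N,N-Diisopropylcarbamoyllithium F11 is generated from N,N-diisopropylformamide and LiN(iPr)2 at −95 °C in the presence of 26 and should add to C14 with the same facial preference to give the α-hydroxy amide (1S,2R,5S)-2-[(1S,2S,4R)-4-(3,3-diethoxyprop-1-en-2-yl)-2-(diisopropylcarbamoyl)-2-hydroxycyclohexyl]-2-(hydroxymethyl)-8,8-dimethyl-6-oxabicyclo[3.2.1]octan-3-one F12. TsOH·H2O in wet toluene at 80 °C should then bring about N-to-O acyl transfer onto the C10 hydroxyl (lactonisation) and hydrolyse the acetal, giving 32.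

Further compounds
F1 | step 7 | [(dimethyl(propan-2-yloxy)silyl)methyl]magnesium chloride | CC(C)O[Si](C)(C)C[Mg]Cl
F2 | step 7 | (5R,6S)-5-{[dimethyl(propan-2-yloxy)silyl]methyl}-6-(hydroxymethyl)-4,4-dimethylcyclohex-2-en-1-one | O=C1C=CC(C)(C)[C@H](C[Si](C)(C)OC(C)C)[C@H]1CO
F3 | step 7 | (5R,6S)-5,6-bis(hydroxymethyl)-4,4-dimethylcyclohex-2-en-1-one | O=C1C=CC(C)(C)[C@H](CO)[C@H]1CO
F4 | step 17 | (1S,2R,5S)-2-(hydroxymethyl)-8,8-dimethyl-2-[(4R)-2-oxo-4-(prop-1-en-2-yl)cyclohexyl]-6-oxabicyclo[3.2.1]octan-3-one, C8 unspecified | C=C(C)[C@@H]1CCC(C(=O)C1)[C@]2(CO)C(=O)C[C@@H]3OC[C@H]2C3(C)C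
F5 | step 17 | (1S,2R,5S)-2-(hydroxymethyl)-8,8-dimethyl-2-[(1S,4R)-2-oxo-4-(prop-1-en-2-yl)cyclohexyl]-6-oxabicyclo[3.2.1]octan-3-one | C=C(C)[C@@H]1CC[C@H](C(=O)C1)[C@]2(CO)C(=O)C[C@@H]3OC[C@H]2C3(C)C
F6 | step 17 | (1S,2R,5S)-2-[(1S,2S,4R)-2-(1,3-dithian-2-yl)-2-hydroxy-4-(prop-1-en-2-yl)cyclohexyl]-2-(hydroxymethyl)-8,8-dimethyl-6-oxabicyclo[3.2.1]octan-3-one | C=C(C)[C@@H]1CC[C@H]([C@](O)(C2SCCCS2)C1)[C@]3(CO)C(=O)C[C@@H]4OC[C@H]3C4(C)C
F7 | step 17 | (1S,2R,5S)-2-[(1S,2S,4R)-2-formyl-2-hydroxy-4-(prop-1-en-2-yl)cyclohexyl]-2-(hydroxymethyl)-8,8-dimethyl-6-oxabicyclo[3.2.1]octan-3-one | C=C(C)[C@@H]1CC[C@H]([C@](O)(C=O)C1)[C@]2(CO)C(=O)C[C@@H]3OC[C@H]2C3(C)C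
F8 | step 17 | isopropenyl analogue of lactol 31 (CH3 in place of the C3 aldehyde, C12 unspecified) | C=C(C)[C@@H]1CC[C@H]2[C@]3(COC(O)[C@]2(O)C1)C(=O)C[C@@H]1OC[C@H]3C1(C)C
F9 | step 17 | isopropenyl analogue of 32 (CH3 in place of the C3 aldehyde) | C=C(C)[C@@H]1CC[C@H]2[C@]3(COC(=O)[C@]2(O)C1)C(=O)C[C@@H]1OC[C@H]3C1(C)C
F10 | step 17 | allylic alcohol analogue of 32 (CH2OH in place of the C3 aldehyde) | C=C(CO)[C@@H]1CC[C@H]2[C@]3(COC(=O)[C@]2(O)C1)C(=O)C[C@@H]1OC[C@H]3C1(C)C
F11 | step 18 | N,N-diisopropylcarbamoyllithium | [Li]C(=O)N(C(C)C)C(C)C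
F12 | step 18 | (1S,2R,5S)-2-[(1S,2S,4R)-4-(3,3-diethoxyprop-1-en-2-yl)-2-(diisopropylcarbamoyl)-2-hydroxycyclohexyl]-2-(hydroxymethyl)-8,8-dimethyl-6-oxabicyclo[3.2.1]octan-3-one | C=C(C(OCC)OCC)[C@@H]1CC[C@H]([C@](O)(C(=O)N(C(C)C)C(C)C)C1)[C@]2(CO)C(=O)C[C@@H]3OC[C@H]2C3(C)C
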